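Everything rests on disconnecting ring C of the lower (epiafzelechin) unit across C2–C3. C2, the O1-bound carbon that carries ring B, is read as the carbonyl carbon of a 4-benzyloxybenzoate on the ring A phenol, and C3–C4 as an ortho-allyl group put in place by a Claisen rearrangement. A titanium-mediated carbonyl olefination–olefin metathesis cascade then welds the ester carbon to the internal allyl carbon and closes ring C as a flav-2-ene in one operation; its precursor is a plain 2-allylaryl benzoate. Oxidation of the prochiral C2=C3 enol ether to the flavan-3-one and one dynamic kinetic hydrogenation set both stereocentres cis. The 2,4-cis upper flavan arises from an organocatalytic ortho-quinone methide cycloaddition.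

Key step: step 7

Remark: 5-(benzyloxy)-2-bromophenol and 4-(benzyloxy)styrene are taken as purchasable, and the sense of induction of the chiral catalyst in step 9 is assigned by analogy with simpler substrates, the antipodal catalyst being the remedy if it proves reversed; the sense in step 4 is not assigned in advance.

Step 1
Reactants: 1 3,5-bis(benzyloxy)phenol; 2 paraformaldehyde
Product: 4 4,6-bis(benzyloxy)-2-hydroxybenzaldehyde, via salicyl alcohol 3 (not isolated)
Conditions: MgCl2, Et3N, (CH2O)n, MeCN, reflux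
Reagents that add atoms: none
Why: Magnesium phenoxide-directed ortho-formylation (Casnati–Skattebøl reaction): the chelated phenoxide is hydroxymethylated only ortho to oxygen (both ortho sites are equivalent), and a second formaldehyde oxidises the benzylic alkoxide by hydride transfer, so the site between the two benzyloxy groups stays free.

Step 2
Reactants: 4 4,6-bis(benzyloxy)-2-hydroxybenzaldehyde; 5 allyl bromide
Product: 6 2-(allyloxy)-4,6-bis(benzyloxy)benzaldehyde
Conditions: K2CO3, DMF, 60 °C
Reagents that add atoms: none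
Why: Williamson etherification of the chelated phenol; the allyl group masks the future O1 and is the latent C3–C4 unit of ring C.

Step 3
Reactants: 6 2-(allyloxy)-4,6-bis(benzyloxy)benzaldehyde; 7 5-(benzyloxy)-2-bromophenol
Product: 9 [2-(allyloxy)-4,6-bis(benzyloxy)phenyl][4-(benzyloxy)-2-hydroxyphenyl]methanol (racemic), via dilithiated phenol 8 (not isolated)
Conditions: 7, n-BuLi (2.1 equiv), THF, −78 to 0 °C; then 6, −78 °C; aq NH4Cl
Reagents that add atoms: none
Why: Deprotonation followed by bromine–lithium exchange gives the ortho-lithiated lithium phenoxide, which adds 1,2 to the aldehyde; the carbinol configuration is immaterial because this centre is ionised in step 4.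

Step 4
Reactants: 9 [2-(allyloxy)-4,6-bis(benzyloxy)phenyl][4-(benzyloxy)-2-hydroxyphenyl]methanol; 10 4-(benzyloxy)styrene
Product: 12 (2S,4S)-4-[2-(allyloxy)-4,6-bis(benzyloxy)phenyl]-7-(benzyloxy)-2-[4-(benzyloxy)phenyl]chromane, via ortho-quinone methide 11 (not isolated)
Conditions: 3,3'-bis(2,4,6-triisopropylphenyl)-BINOL N-triflylphosphoramide (5 mol %, its handedness selected for (2S,4S)-12), 4 Å MS, CH2Cl2, −20 °C
Reagents that add atoms: none
Why: Chiral Brønsted acid-catalysed dehydration to the ortho-quinone methide and inverse-electron-demand hetero-Diels–Alder reaction with the styrene (its CH2 attacks the methide carbon, oxygen captures the benzylic carbon); the endo transition state should place the two aryl groups 2,4-cis, and the acid hydrogen-bonded to the quinone methide oxygen should select the face that gives (2S,4S).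

Step 5
Reactants: 12 (2S,4S)-4-[2-(allyloxy)-4,6-bis(benzyloxy)phenyl]-7-(benzyloxy)-2-[4-(benzyloxy)phenyl]chromane
Product: 13 2-allyl-3,5-bis(benzyloxy)-6-{(2S,4S)-7-(benzyloxy)-2-[4-(benzyloxy)phenyl]chroman-4-yl}phenol
Conditions: PhNEt2, 190 °C
Reagents that add atoms: none
Why: Aromatic Claisen rearrangement ([3,3] shift then tautomerisation) to the only free ortho position, which frees the O1 phenol and places the allyl group on C4a; the flavan stereocentres are not involved.

Step 6
Reactants: 13 2-allyl-3,5-bis(benzyloxy)-6-{(2S,4S)-7-(benzyloxy)-2-[4-(benzyloxy)phenyl]chroman-4-yl}phenol; 14 4-(benzyloxy)benzoyl chloride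
Product: 15 2-allyl-3,5-bis(benzyloxy)-6-{(2S,4S)-7-(benzyloxy)-2-[4-(benzyloxy)phenyl]chroman-4-yl}phenyl 4-(benzyloxy)benzoate
Conditions: Et3N, DMAP (cat.), CH2Cl2, 0 °C to rt
Reagents that add atoms: none
Why: DMAP-catalysed O-acylation of the hindered phenol; the ester carbonyl carbon, already bonded to O1 and ring B, is the future C2.

Step 7
Reactants: 15 2-allyl-3,5-bis(benzyloxy)-6-{(2S,4S)-7-(benzyloxy)-2-[4-(benzyloxy)phenyl]chroman-4-yl}phenyl 4-(benzyloxy)benzoate
Product: 17 5,7-bis(benzyloxy)-2-[4-(benzyloxy)phenyl]-8-{(2S,4S)-7-(benzyloxy)-2-[4-(benzyloxy)phenyl]chroman-4-yl}-4H-chromene (flav-2-ene), via vinyl ether 16 (not isolated)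
Conditions: Tebbe reagent Cp2Ti(μ-Cl)(μ-CH2)AlMe2 (4 equiv), pyridine (cat.), THF, 0 to 25 °C, then 70 °C
Reagents that add atoms: none
Why: The titanium methylidene Cp2Ti=CH2 first olefinates the aryl ester carbonyl through an oxatitanacyclobutane to give the 1-arylvinyl aryl ether 16; on warming, excess methylidene converts the terminal allyl alkene into a titanium alkylidene at C3, which undergoes intramolecular [2+2] addition to the enol ether C2=CH2 and cycloreversion, so that ethylene is expelled overall and C2=C3 is formed. The closest known reaction type is the Tebbe-mediated olefinic ester cyclization (carbonyl olefination–ring-closing metathesis cascade) used for cyclic enol ethers. Ring C closes as a six-membered ring by ring-closing metathesis with the new alkene endocyclic, and ring A holds O1 and C4 cis, which preorganises the two reacting carbons. No stereocentre is formed: C2 and C3 are delivered as a prochiral enol ether at the right oxidation level for steps 8 and 9. The step needs chemoselectivity for one carbonyl and one alkene and freedom from acid, since the flav-2-ene protonates at C3; 15 has no other carbonyl or alkene, benzyl ethers and the flavan are inert to the reagent, and pyridine tempers the Lewis acidic aluminium.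

Step 8
Reactants: 17 5,7-bis(benzyloxy)-2-[4-(benzyloxy)phenyl]-8-{(2S,4S)-7-(benzyloxy)-2-[4-(benzyloxy)phenyl]chroman-4-yl}-4H-chromene
Product: 20 5,7-bis(benzyloxy)-2-[4-(benzyloxy)phenyl]-8-{(2S,4S)-7-(benzyloxy)-2-[4-(benzyloxy)phenyl]chroman-4-yl}chroman-3-one (C2 epimers), via C3-alkylborane 18 (not isolated), via trans-flavan-3-ol 19 (not isolated)
Conditions: BH3·THF, THF, 0 °C; then NMO, Pr4N[RuO4] (cat.), 4 Å MS, CH2Cl2, rt
Reagents that add atoms: N-methylmorpholine N-oxide, C[N+]1([O-])CCOCC1
Why: Hydroboration puts boron on C3 (beta to O1, remote from ring B) by syn addition, and N-oxide oxidation of the C–B bond followed by perruthenate oxidation takes it to the ketone in the same flask (hydroboration–oxidation to the carbonyl level); the configurations at C2 and C3 do not matter here because step 9 resets both.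

Step 9
Reactants: 20 5,7-bis(benzyloxy)-2-[4-(benzyloxy)phenyl]-8-{(2S,4S)-7-(benzyloxy)-2-[4-(benzyloxy)phenyl]chroman-4-yl}chroman-3-one
Product: 21 (2R,3R)-5,7-bis(benzyloxy)-2-[4-(benzyloxy)phenyl]-8-{(2S,4S)-7-(benzyloxy)-2-[4-(benzyloxy)phenyl]chroman-4-yl}chroman-3-ol
Conditions: RuCl2[(S)-binap][(R,R)-dpen] (1 mol %), KOtBu, H2 (10 atm), i-PrOH/toluene, rt, degassed
Reagents that add atoms: none
Why: Noyori-type bifunctional ruthenium hydrogenation under dynamic kinetic resolution: KOtBu epimerises the acidic C2 (alpha to the ketone and benzylic) through the enolate, the catalyst should reduce the (2R)-ketone selectively and deliver hydride to the carbonyl face anti to ring B, so C2 (R) and C3 (R, hydroxyl cis to ring B) are set together under catalyst control, as in the cis-selective reduction of 2-substituted cyclohexanones; benzyl ethers are untouched.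

Step 10
Reactants: 21 (2R,3R)-5,7-bis(benzyloxy)-2-[4-(benzyloxy)phenyl]-8-{(2S,4S)-7-(benzyloxy)-2-[4-(benzyloxy)phenyl]chroman-4-yl}chroman-3-ol
Product: 22 (2R,3R)-2-(4-hydroxyphenyl)-8-[(2S,4S)-7-hydroxy-2-(4-hydroxyphenyl)chroman-4-yl]chromane-3,5,7-triol
Conditions: H2 (1 atm), Pd(OH)2/C, THF/MeOH, rt
Reagents that add atoms: none
Why: Hydrogenolysis of the six benzyl aryl ethers under mild neutral conditions, which should leave the ring benzylic C–O bonds, the C4–C8 interflavan bond and all four stereocentres intact.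

Compound list
1 | 3,5-bis(benzyloxy)phenol | Oc1cc(OCc2ccccc2)cc(OCc2ccccc2)c1 | starting material
2 | paraformaldehyde (drawn as formaldehyde) | C=O | starting material
3 | 3,5-bis(benzyloxy)-2-(hydroxymethyl)phenol (salicyl alcohol, magnesium-bound in the flask) | OCc1c(O)cc(OCc2ccccc2)cc1OCc1ccccc1 | intermediate (not isolated)
4 | 4,6-bis(benzyloxy)-2-hydroxybenzaldehyde | O=Cc1c(O)cc(OCc2ccccc2)cc1OCc1ccccc1 | intermediate
5 | allyl bromide | C=CCBr | starting material
6 | 2-(allyloxy)-4,6-bis(benzyloxy)benzaldehyde | O=Cc1c(OCC=C)cc(OCc2ccccc2)cc1OCc1ccccc1 | intermediate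
7 | 5-(benzyloxy)-2-bromophenol | Oc1cc(OCc2ccccc2)ccc1Br | starting material
8 | lithium 5-(benzyloxy)-2-lithiophenoxide | [Li]Oc1cc(OCc2ccccc2)ccc1[Li] | intermediate (not isolated)
9 | [2-(allyloxy)-4,6-bis(benzyloxy)phenyl][4-(benzyloxy)-2-hydroxyphenyl]methanol, racemic | OC(c1ccc(OCc2ccccc2)cc1O)c1c(OCC=C)cc(OCc2ccccc2)cc1OCc1ccccc1 | intermediate
10 | 4-(benzyloxy)styrene | C=Cc1ccc(OCc2ccccc2)cc1 | starting material
11 | 6-{[2-(allyloxy)-4,6-bis(benzyloxy)phenyl]methylidene}-3-(benzyloxy)cyclohexa-2,4-dien-1-one (ortho-quinone methide) | O=C1C=C(OCc2ccccc2)C=CC1=Cc1c(OCC=C)cc(OCc2ccccc2)cc1OCc1ccccc1 | intermediate (not isolated)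
12 | (2S,4S)-4-[2-(allyloxy)-4,6-bis(benzyloxy)phenyl]-7-(benzyloxy)-2-[4-(benzyloxy)phenyl]chromane (2,4-cis) | O(Cc1ccccc1)c1ccc([C@@H]2C[C@H](c3c(OCc4ccccc4)cc(OCc4ccccc4)cc3OCC=C)c3ccc(OCc4ccccc4)cc3O2)cc1 | intermediate
13 | 2-allyl-3,5-bis(benzyloxy)-6-{(2S,4S)-7-(benzyloxy)-2-[4-(benzyloxy)phenyl]chroman-4-yl}phenol | O(Cc1ccccc1)c1ccc([C@@H]2C[C@H](c3c(OCc4ccccc4)cc(OCc4ccccc4)c(CC=C)c3O)c3ccc(OCc4ccccc4)cc3O2)cc1 | intermediate
14 | 4-(benzyloxy)benzoyl chloride | O=C(Cl)c1ccc(OCc2ccccc2)cc1 | starting material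
15 | 4-(benzyloxy)benzoate ester of phenol 13 | O(Cc1ccccc1)c1ccc([C@@H]2C[C@H](c3c(OCc4ccccc4)cc(OCc4ccccc4)c(CC=C)c3OC(=O)c3ccc(OCc4ccccc4)cc3)c3ccc(OCc4ccccc4)cc3O2)cc1 | intermediate
16 | 1-[4-(benzyloxy)phenyl]vinyl ether of phenol 13 | O(Cc1ccccc1)c1ccc([C@@H]2C[C@H](c3c(OCc4ccccc4)cc(OCc4ccccc4)c(CC=C)c3OC(=C)c3ccc(OCc4ccccc4)cc3)c3ccc(OCc4ccccc4)cc3O2)cc1 | intermediate (not isolated)
17 | 5,7-bis(benzyloxy)-2-[4-(benzyloxy)phenyl]-8-{(2S,4S)-7-(benzyloxy)-2-[4-(benzyloxy)phenyl]chroman-4-yl}-4H-chromene | O(Cc1ccccc1)c1ccc([C@@H]2C[C@H](c3c(OCc4ccccc4)cc(OCc4ccccc4)c4c3OC(c3ccc(OCc5ccccc5)cc3)=CC4)c3ccc(OCc4ccccc4)cc3O2)cc1 | intermediate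
18 | 2,3-trans 3-boranyl adduct of 17 (boron on C3; both lower-unit diastereomers, C2 and C3 left open in the SMILES) | O(Cc1ccccc1)c1ccc([C@@H]2C[C@H](c3c(OCc4ccccc4)cc(OCc4ccccc4)c4c3OC(c3ccc(OCc5ccccc5)cc3)C(B)C4)c3ccc(OCc4ccccc4)cc3O2)cc1 | intermediate (not isolated)
19 | 2,3-trans flavan-3-ol from 18 (both lower-unit diastereomers, C2 and C3 left open in the SMILES) | O(Cc1ccccc1)c1ccc([C@@H]2C[C@H](c3c(OCc4ccccc4)cc(OCc4ccccc4)c4c3OC(c3ccc(OCc5ccccc5)cc3)C(O)C4)c3ccc(OCc4ccccc4)cc3O2)cc1 | intermediate (not isolated)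
20 | 5,7-bis(benzyloxy)-2-[4-(benzyloxy)phenyl]-8-{(2S,4S)-7-(benzyloxy)-2-[4-(benzyloxy)phenyl]chroman-4-yl}chroman-3-one (C2 epimers) | O(Cc1ccccc1)c1ccc([C@@H]2C[C@H](c3c(OCc4ccccc4)cc(OCc4ccccc4)c4c3OC(c3ccc(OCc5ccccc5)cc3)C(=O)C4)c3ccc(OCc4ccccc4)cc3O2)cc1 | intermediate
21 | (2R,3R)-5,7-bis(benzyloxy)-2-[4-(benzyloxy)phenyl]-8-{(2S,4S)-7-(benzyloxy)-2-[4-(benzyloxy)phenyl]chroman-4-yl}chroman-3-ol (2,3-cis) | O(Cc1ccccc1)c1ccc([C@@H]2C[C@H](c3c(OCc4ccccc4)cc(OCc4ccccc4)c4c3O[C@H](c3ccc(OCc5ccccc5)cc3)[C@H](O)C4)c3ccc(OCc4ccccc4)cc3O2)cc1 | intermediate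
22 | (2R,3R)-2-(4-hydroxyphenyl)-8-[(2S,4S)-7-hydroxy-2-(4-hydroxyphenyl)chroman-4-yl]chromane-3,5,7-triol | Oc1ccc([C@@H]2C[C@H](c3c(O)cc(O)c4c3O[C@H](c3ccc(O)cc3)[C@H](O)C4)c3ccc(O)cc3O2)cc1 | target

Total step count: 10. Longest linear sequence: 10 steps (1 to 22).

Steps most likely to fail

Step 7 (key step): the cascade may stop at the vinyl ether because the titanium alkylidene does not engage the hindered 1-arylvinyl ether, or Lewis acidic aluminium may ionise the product enol ether. The fallback sets out from 15 and comes back at 17. Lemieux–Johnson cleavage of the allyl group (OsO4 cat., NaIO4, 2,6-lutidine, dioxane/H2O) should give the arylacetaldehyde benzoate F1. An intramolecular McMurry-type aldehyde–ester coupling with low-valent titanium (TiCl3, Zn, DME, reflux, slow addition) then forms the same C2=C3 bond by reductive carbonyl coupling instead of metathesis.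

Step 4: the doubly ortho-substituted, strongly stabilised quinone methide may react sluggishly, so that the styrene oligomerises, or the catalyst may discriminate the faces poorly. The fallback sets out from 9 and comes back at 12. Cycloaddition promoted by an achiral acid ((PhO)2P(O)OH, CH2Cl2, rt) should still be cis-selective through the endo transition state and give racemic material, that is 12 together with its (2R,4R)-enantiomer F2. The enantiomers are then separated by preparative chromatography on a chiral stationary phase, so control moves from catalysis to resolution.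

Step 9: facial discrimination may be weak for a ketone with no aryl group directly on the carbonyl, C2 epimerisation may be slower than hydrogenation, and the enolate may be lost to air oxidation. The fallback sets out from 20 and comes back at 21. Substrate-controlled reduction with L-Selectride LiBH(s-Bu)3 (THF, −78 °C) should deliver hydride equatorially and give only 2,3-cis alcohols, that is 21 and its lower-unit (2S,3S)-diastereomer F3. These are diastereomers and should separate on silica; F3 is returned to 20 by Dess–Martin oxidation.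

Further compounds
F1 | step 7 | 3,5-bis(benzyloxy)-2-(2-oxoethyl)-6-{(2S,4S)-7-(benzyloxy)-2-[4-(benzyloxy)phenyl]chroman-4-yl}phenyl 4-(benzyloxy)benzoate | O(Cc1ccccc1)c1ccc([C@@H]2C[C@H](c3c(OCc4ccccc4)cc(OCc4ccccc4)c(CC=O)c3OC(=O)c3ccc(OCc4ccccc4)cc3)c3ccc(OCc4ccccc4)cc3O2)cc1
F2 | step 4 | (2R,4R)-enantiomer of 12 | O(Cc1ccccc1)c1ccc([C@H]2C[C@@H](c3c(OCc4ccccc4)cc(OCc4ccccc4)cc3OCC=C)c3ccc(OCc4ccccc4)cc3O2)cc1
F3 | step 9 | (2S,3S)-lower-unit diastereomer of 21 | O(Cc1ccccc1)c1ccc([C@@H]2C[C@H](c3c(OCc4ccccc4)cc(OCc4ccccc4)c4c3O[C@@H](c3ccc(OCc5ccccc5)cc3)[C@@H](O)C4)c3ccc(OCc4ccccc4)cc3O2)cc1
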